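Remark: lignan numbering is used (C7/C7' benzylic carbons, C8/C8' stereocentres, C9/C9' hydroxymethyl carbons). The target SMILES is read as the (8R,8'R) isomer, i.e. the (2R,3R)-butane-1,4-diol.

## The problem

5,5'-Dimethoxysecoisolariciresinol (16) is an open-chain, C2-symmetric 2,3-dibenzylbutane-1,4-diol: a backbone C7–C8–C8'–C7' whose inner carbons each carry a hydroxymethyl group (C9, C9') and whose ends each carry a 4-hydroxy-3,5-dimethoxyphenyl (syringyl) ring. No ring in the target imposes order, so the two adjacent stereocentres C8 and C8' (both R) must be set on a chain, with absolute configuration introduced at one and relayed to the other. Relay becomes possible when C9 and C9' are tied through oxygen into a γ-butyrolactone: the substituent at C8 then directs a group or a proton at C8' to the trans position, and C8', being α to the carbonyl, can be equilibrated. The free syringyl phenols are electron-rich and easily oxidised, especially in base under air, and the 1,4-diol cyclodehydrates to a tetrahydrofuran under acid. The phenols therefore have to stay masked through all organometallic and basic steps, and the final unmasking has to be neutral. Because the two halves are identical, a cis (meso-type) by-product is a removable diastereomer, whereas the enantiomer is not, so the source of absolute configuration must be clean. The enabling feature is the pattern at C8: a methylene leading to an arene (C7), an oxymethylene (C9) and a bond to a carbon (C8') that can carry two carbonyl groups. This is what remains when the unsubstituted cyclopropane methylene of a 1-alkoxycarbonyl-3-oxabicyclo[3.1.0]hexan-2-one is opened by an aryl nucleophile: ring-fusion carbon C5 becomes C8, C6 becomes C7, C4 becomes C9, and the doubly activated C1 emerges as an enolate at C8' ready to accept C7'.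

## Retrosynthesis

**16 ⇒ 15 (two phenolic O–benzyl bonds).** The phenols are carried as benzyl ethers to the last step. Benzyl is preferred to silyl or acetal groups because it survives magnesium insertion, cuprate chemistry, hot chloride in DMSO and LiAlH4, and leaves by neutral hydrogenolysis. The forward step only has to cleave two O–CH2Ph bonds without touching the diol.

**15 ⇒ 14 (C9'–O reduction level; C9–O–C9' tied as a lactone).** The diol is the reduction product of trans-lactone 14. The lactone is the better intermediate than the open diol because its ring makes C8 and C8' communicate. The forward step is a plain LiAlH4 reduction that must not enolise C8'.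

**14 ⇒ 12 (C8'–H back to C8'–CO2Me).** Adding a methoxycarbonyl group at C8' turns that carbon into a malonate-type centre that can be generated as a stabilised enolate. Forward, this calls for demethoxycarbonylation and equilibration of the freed α-centre to the trans lactone. This is the price of the activation and costs one step.

**12 ⇒ 3 + 6 + 10 (aryl–C7 and C7'–C8').** These two cuts reduce 12 to a seven-carbon bicyclic lactone ester 3, an aryl Grignard reagent 6 and a benzylic bromide 10. Cutting at C7–C8 instead would require an acyl-anion equivalent for the aryl carbon and later removal of the activating atoms. Cutting at C8–C8' (dimerising two C6–C3 halves) offers no simple handle on absolute configuration. The aryl–C7 cut uses the arene as an ordinary nucleophile and lets the stereocentre come from the chiral pool. The forward reaction must attack the cyclopropane CH2 rather than a carbonyl group and then C-alkylate the resulting enolate.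

**3 ⇒ 1 + 2 (C1–C5, C1–C6 and the lactone C–O bond).** The cyclopropane lactone is the annulation product of (R)-epichlorohydrin 1 and dimethyl malonate 2. A catalytic asymmetric cyclopropanation of an allyl diazomalonate would reach the same ring system, but needs a diazo compound and a chiral catalyst where the chiral pool gives it in one step. The forward reaction must follow the epoxide-opening pathway so that the configuration of 1 is transferred cleanly.

**6 ⇒ 5 ⇒ 4 and 10 ⇒ 9 ⇒ 8 ⇒ 7 (functional-group changes).** Grignard reagent 6 comes from aryl bromide 5, the benzyl ether of commercial 4-bromo-2,6-dimethoxyphenol 4. Bromide 10 comes from alcohol 9, obtained by reduction of aldehyde 8, the benzyl ether of syringaldehyde 7. Both branches are routine.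

## Roads not taken

**Alternative 1:** Double decarboxylative arylation of a chiral adipate.
- **Cut and key step:** Both aryl–C7 bonds are cut at once, leading back to two equivalents of aryl bromide 5 and the bis(N-hydroxyphthalimide) ester A2 of a (3R,4R)-3,4-bis(silyloxymethyl)adipic acid. Forward, reductive nickel electrocatalysis (NiBr2, 4,4'-di-tert-butyl-2,2'-bipyridine, sacrificial anode) would expel CO2 twice from A2 and arylate both primary radicals to give bis-silyl ether A1. Desilylation and hydrogenolysis would finish.
- **Merits:** One operation forms both benzylic bonds and exploits the C2 symmetry fully. Both stereocentres exist before the key step, and neither is α to a carbonyl or a radical afterwards, so nothing can epimerise. In this respect it is better than the chosen plan, whose C8' is fixed only by equilibration of lactone 14.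
- **Weak points:** Every molecule must undergo two successive C(sp3)–C(sp2) couplings, so protodecarboxylation, alkyl dimerisation or hydrolysis of an activated ester at either end gives mono-arylated material that is hard to remove. Bromide 5 is electron-rich and adds slowly to low-valent nickel, which gives those side reactions time. A2 is not a chiral-pool compound: it needs its own asymmetric synthesis and several functional-group operations. Two carboxyl carbons and two phthalimide units are discarded.
- **Comparison:** The route is longer and rests on a double coupling without close precedent for such an arene. Against its stereochemical security the chosen plan sets a one-step chiral-pool entry and polar steps that each have direct precedent on the same lactone.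

**Alternative 2:** Conjunctive coupling of a vinylboron ate complex.
- **Cut and key step:** Aryl–C7 and C8–C8' are cut. The ate complex from enantioenriched secondary boronate A4 and vinylmagnesium bromide A5 would react with aryl bromide 5 under Pd(OAc)2, a Mandyphos-type ferrocenyl bisphosphine and NaOTf. The arylpalladium species activates the vinyl group, C8' migrates from boron to the inner carbon with retention, and reductive elimination forms aryl–C7, giving boronate A3 with C8 set by the ligand. C9 is still missing: a one-carbon homologation of A3 with a chloromethyllithium (Matteson type) and oxidation would be needed, then hydrogenolysis of three benzyl ethers.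
- **Merits:** C8 is created under catalyst control, kinetically and independently of substrate bias. The method is modular and would serve unsymmetrical analogues or the other diastereomer. The chosen plan shares the modularity, since 6 and 10 enter separately, but not the freedom to choose the diastereomer.
- **Weak points:** The key step leaves the skeleton one carbon short, and homologation of a secondary boronate flanked by two branched carbons is sluggish. Migration of a secondary alkyl group is the least favourable case of this coupling, and an electron-rich aryl bromide is a less reactive partner than a triflate. A4 needs its own enantioselective synthesis, so two independent asymmetric operations are spent on a C2-symmetric target, with a matched/mismatched question at the coupling. Ligand and palladium are costly.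
- **Comparison:** It has more steps and less precedent on hindered substrates. It is better only in setting both centres kinetically, against which the chosen plan sets brevity and cheap reagents.

**Alternative 3:** Three-component dithiane addition and benzylation on a chiral butenolide.
- **Cut and key step:** C7–C8 and C7'–C8' are cut. The lithio derivative of dithiane A8 (made from aldehyde 8) would add to C4 of 5-menthyloxybutenolide A7 anti to the menthyloxy group. The lactone enolate would be benzylated in the same flask by bromide 10, trans to the new substituent, to give the all-trans lactone A6. Desulfurisation with Raney Ni, LiAlH4 reduction (which opens the acetal lactone directly to the 1,4-diol) and hydrogenolysis would complete the synthesis.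
- **Merits:** Both stereocentres are set kinetically in one flask by a clear steric model (the acetal centre controls C8, C8 controls C8'). No equilibration is needed, the sequence is established for dibenzylbutane lignans, and the length is about the same. This is the strongest competitor, and in control of C8' it is probably better than the chosen plan.
- **Weak points:** The auxiliary is stoichiometric, and A7 requires a photo-oxygenation and a crystallisation-driven separation of acetal epimers. The aryl carbon must be used in umpolung form, with a dithiol and n-BuLi at low temperature. Desulfurisation needs a large excess of Raney Ni, which may strip the benzyl ethers before the hydride step. The auxiliary, two sulfur atoms and a three-carbon tether are discarded.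
- **Comparison:** The chosen plan uses the arene directly as a nucleophile with catalytic copper, needs no sulfur and draws its stereocentre from a one-step chiral-pool annulation. It pays with the need to equilibrate C8' and with dependence on how cleanly the configuration of 1 is transferred.

Key step: step 7

## Route

Step 1
Reactants: 1 (R)-epichlorohydrin; 2 dimethyl malonate
Product: 3 methyl (1S,5R)-2-oxo-3-oxabicyclo[3.1.0]hexane-1-carboxylate
Conditions: NaOMe (1.1 equiv), MeOH, 25 °C then 65 °C
Reagents that add atoms: none
Why: Malonate–epichlorohydrin annulation: the sodiomalonate opens the epoxide at its CH2, the alkoxide displaces chloride to form a new epoxide, and the malonate carbanion opens that epoxide at the stereogenic carbon with inversion (3-exo-tet), so (R)-1 should give (1S,5R)-3; the freed alkoxide then lactonises onto the cis ester.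

Step 2
Reactants: 4 4-bromo-2,6-dimethoxyphenol
Product: 5 2-(benzyloxy)-5-bromo-1,3-dimethoxybenzene
Conditions: BnBr, K2CO3, DMF, 60 °C
Reagents that add atoms: benzyl bromide, BrCc1ccccc1
Why: Williamson etherification of the phenoxide with a reactive benzylic halide; the aryl bromide is inert to carbonate.

Step 3
Reactants: 5 2-(benzyloxy)-5-bromo-1,3-dimethoxybenzene
Product: 6 (4-benzyloxy-3,5-dimethoxyphenyl)magnesium bromide (THF solution, titrated and used directly)
Conditions: Mg turnings, I2 (cat.), THF, 65 °C
Reagents that add atoms: magnesium, [Mg]
Why: Grignard formation by insertion of magnesium into the aryl–bromine bond; the closely related 3,4,5-trialkoxyphenyl bromides form Grignard reagents this way, and the aryl ethers are inert.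

Step 4
Reactants: 7 syringaldehyde
Product: 8 4-(benzyloxy)-3,5-dimethoxybenzaldehyde
Conditions: BnBr, K2CO3, DMF, 60 °C
Reagents that add atoms: benzyl bromide, BrCc1ccccc1
Why: Williamson etherification; the aldehyde, which has no α-hydrogen, is untouched by carbonate.

Step 5
Reactants: 8 4-(benzyloxy)-3,5-dimethoxybenzaldehyde
Product: 9 [4-(benzyloxy)-3,5-dimethoxyphenyl]methanol
Conditions: NaBH4, MeOH–THF, 0 °C
Reagents that add atoms: none
Why: Borohydride reduction of an aromatic aldehyde to the benzylic alcohol; the ethers are inert.

Step 6
Reactants: 9 [4-(benzyloxy)-3,5-dimethoxyphenyl]methanol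
Product: 10 2-(benzyloxy)-5-(bromomethyl)-1,3-dimethoxybenzene
Conditions: PBr3, Et2O, 0 °C; used without storage
Reagents that add atoms: phosphorus tribromide, BrP(Br)Br
Why: Conversion of a benzylic alcohol into the bromide through its phosphite ester and SN2 displacement by bromide; the low temperature and short contact time protect the benzyl ether and the activated benzylic bromide.

Step 7
Reactants: 3 methyl (1S,5R)-2-oxo-3-oxabicyclo[3.1.0]hexane-1-carboxylate; 6 (4-benzyloxy-3,5-dimethoxyphenyl)magnesium bromide; 10 2-(benzyloxy)-5-(bromomethyl)-1,3-dimethoxybenzene
Product: 12 methyl (3R,4R)-3,4-bis(4-benzyloxy-3,5-dimethoxybenzyl)-2-oxotetrahydrofuran-3-carboxylate, via bromomagnesium lactone enolate 11 (not isolated)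
Conditions: 6 (1.2 equiv), CuI (15 mol%), THF, −30 °C; then 10 (1.5 equiv), DMPU, −30 → 40 °C
Reagents that add atoms: none
Why: CuI and 6 form an arylcuprate of monovalent copper that attacks the unsubstituted cyclopropane carbon C6 of 3 in an SN2-like homoconjugate addition (formally through a trivalent alkylcopper that reductively eliminates), breaking the C1–C6 bond and leaving enolate 11, which is stabilised by both carbonyl groups. Bromide 10, added with DMPU to loosen the chelated magnesium enolate, then C-benzylates C3, so aryl–C7 and C7'–C8' are formed in one flask. The closest known reaction types are the copper-catalysed Grignard opening of cyclopropane-1,1-dicarboxylates and of this same lactone ester, and the alkylation of α-alkoxycarbonyl butyrolactone enolates. No ring is closed; the cyclopropane opens and the lactone persists. C4 of 12 (the future C8) is the former ring-fusion carbon C5 of 3, none of whose bonds changes, so its configuration is the one delivered by 1. The new quaternary centre C3 is set by approach of 10 to the enolate face anti to the C4 arylmethyl arm (trans, 3R); it is erased in step 8, so its diastereomeric purity is not critical. The step needs attack at C6 rather than at a carbonyl group (soft cuprate, low temperature, geminal activation), at C6 rather than the more substituted C5 (sterics), and C- rather than O-alkylation (soft benzylic bromide); only a small excess of 6 is used so that little 10 is lost to copper-catalysed aryl–benzyl coupling.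

Step 8
Reactants: 12 methyl (3R,4R)-3,4-bis(4-benzyloxy-3,5-dimethoxybenzyl)-2-oxotetrahydrofuran-3-carboxylate
Product: 14 (3R,4R)-3,4-bis(4-benzyloxy-3,5-dimethoxybenzyl)dihydrofuran-2(3H)-one (trans), via cis lactone epimer 13 (not isolated)
Conditions: LiCl (3 equiv), H2O (2 equiv), DMSO, 150 °C; then KOt-Bu (0.2 equiv), t-BuOH–THF, 25 °C, AcOH quench
Reagents that add atoms: none
Why: Krapcho demethoxycarbonylation: chloride demethylates the ester by SN2, the carboxylate loses CO2 and the lactone enolate is protonated by water, which is expected to leave some cis epimer 13 from protonation anti to the C4 arm; catalytic KOt-Bu then enolises C3 reversibly and funnels the mixture to the thermodynamically preferred trans lactone 14, while the non-enolisable C4 is untouched.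

Step 9
Reactants: 14 (3R,4R)-3,4-bis(4-benzyloxy-3,5-dimethoxybenzyl)dihydrofuran-2(3H)-one
Product: 15 (2R,3R)-2,3-bis(4-benzyloxy-3,5-dimethoxybenzyl)butane-1,4-diol
Conditions: LiAlH4, THF, 0 → 25 °C; Rochelle-salt work-up
Reagents that add atoms: none
Why: Hydride reduction of the lactone to the 1,4-diol through the lactol aluminate; hydride addition outpaces enolisation, so the α-centre keeps its configuration, and the aryl ethers are inert.

Step 10
Reactants: 15 (2R,3R)-2,3-bis(4-benzyloxy-3,5-dimethoxybenzyl)butane-1,4-diol
Product: 16 (2R,3R)-2,3-bis(4-hydroxy-3,5-dimethoxybenzyl)butane-1,4-diol (5,5'-dimethoxysecoisolariciresinol)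
Conditions: H2 (1 atm), 10% Pd/C (palladium on carbon), EtOAc–MeOH, 25 °C
Reagents that add atoms: none
Why: Catalytic hydrogenolysis of the two aryl benzyl ethers under neutral conditions; nothing else is reducible, and the absence of acid and base protects the diol from cyclodehydration and the freed syringyl phenols from oxidation.

## Compound list

1 | (R)-epichlorohydrin | ClC[C@H]1CO1 | starting material
2 | dimethyl malonate | COC(=O)CC(=O)OC | starting material
3 | methyl (1S,5R)-2-oxo-3-oxabicyclo[3.1.0]hexane-1-carboxylate | C1[C@H]2COC(=O)[C@@]12C(=O)OC | intermediate
4 | 4-bromo-2,6-dimethoxyphenol | COc1cc(Br)cc(OC)c1O | starting material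
5 | 2-(benzyloxy)-5-bromo-1,3-dimethoxybenzene | COc1cc(Br)cc(OC)c1OCc1ccccc1 | intermediate
6 | (4-benzyloxy-3,5-dimethoxyphenyl)magnesium bromide | COc1cc([Mg]Br)cc(OC)c1OCc1ccccc1 | intermediate
7 | syringaldehyde (4-hydroxy-3,5-dimethoxybenzaldehyde) | COc1cc(C=O)cc(OC)c1O | starting material
8 | 4-(benzyloxy)-3,5-dimethoxybenzaldehyde | COc1cc(C=O)cc(OC)c1OCc1ccccc1 | intermediate
9 | [4-(benzyloxy)-3,5-dimethoxyphenyl]methanol | COc1cc(CO)cc(OC)c1OCc1ccccc1 | intermediate
10 | 2-(benzyloxy)-5-(bromomethyl)-1,3-dimethoxybenzene | COc1cc(CBr)cc(OC)c1OCc1ccccc1 | intermediate
11 | bromomagnesium enolate of methyl (4R)-4-(4-benzyloxy-3,5-dimethoxybenzyl)-2-oxotetrahydrofuran-3-carboxylate | COC(=O)C1=C(O[Mg]Br)OC[C@@H]1Cc1cc(OC)c(OCc2ccccc2)c(OC)c1 | intermediate (not isolated)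
12 | methyl (3R,4R)-3,4-bis(4-benzyloxy-3,5-dimethoxybenzyl)-2-oxotetrahydrofuran-3-carboxylate | COc1cc(C[C@H]2COC(=O)[C@]2(C(=O)OC)Cc3cc(OC)c(OCc4ccccc4)c(OC)c3)cc(OC)c1OCc1ccccc1 | intermediate
13 | (3S,4R)-3,4-bis(4-benzyloxy-3,5-dimethoxybenzyl)dihydrofuran-2(3H)-one (cis) | COc1cc(C[C@H]2COC(=O)[C@H]2Cc3cc(OC)c(OCc4ccccc4)c(OC)c3)cc(OC)c1OCc1ccccc1 | intermediate (not isolated)
14 | (3R,4R)-3,4-bis(4-benzyloxy-3,5-dimethoxybenzyl)dihydrofuran-2(3H)-one (trans) | COc1cc(C[C@H]2COC(=O)[C@@H]2Cc3cc(OC)c(OCc4ccccc4)c(OC)c3)cc(OC)c1OCc1ccccc1 | intermediate
15 | (2R,3R)-2,3-bis(4-benzyloxy-3,5-dimethoxybenzyl)butane-1,4-diol | COc1cc(C[C@@H](CO)[C@H](CO)Cc2cc(OC)c(OCc3ccccc3)c(OC)c2)cc(OC)c1OCc1ccccc1 | intermediate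
16 | (2R,3R)-2,3-bis(4-hydroxy-3,5-dimethoxybenzyl)butane-1,4-diol (5,5'-dimethoxysecoisolariciresinol) | COc1cc(C[C@@H](CO)[C@H](CO)Cc2cc(OC)c(O)c(OC)c2)cc(OC)c1O | target

## Step count and risk

Total step count: 10 (one step to 3, two to 6, three to 10, four from the key step to the target).
Longest linear sequence: 7 steps, from syringaldehyde through steps 4, 5, 6, 7, 8, 9 and 10.

**Step 7 (key step).**
- **What may go wrong:** The most likely failure is incomplete C-benzylation of enolate 11, because chelated bromomagnesium β-dicarbonyl enolates are weak nucleophiles, so that protonated ring-opened material is recovered on work-up. Bromide 10 may also be lost through copper-catalysed coupling with surplus 6, and 6 may add to a carbonyl group if cuprate formation lags.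
- **Fallback (sets out from 3 and 6, returns at 14):** The ring opening is run alone (6, CuI cat., THF, −30 °C, NH4Cl quench) to give methyl (4R)-4-(4-benzyloxy-3,5-dimethoxybenzyl)-2-oxotetrahydrofuran-3-carboxylate F1. Krapcho demethoxycarbonylation (LiCl, wet DMSO, 140 °C) then gives (4R)-4-(4-benzyloxy-3,5-dimethoxybenzyl)dihydrofuran-2(3H)-one F2. Its lithium enolate (LiN(SiMe3)2, THF, −78 °C) is alkylated by 10 anti to the C4 arm, which should give trans lactone 14 directly under kinetic control. The same two bonds are formed, in separate flasks, and step 8 is bypassed.

**Step 8.**
- **What may go wrong:** Chloride may cleave the lactone at its O–CH2 carbon at 150 °C in competition with ester demethylation. Epimerisation of the cis portion may be incomplete, and the enolate may self-condense during the KOt-Bu treatment. Cis material carried forward would give the meso diol after step 9, a separable diastereomer, so enantiomeric purity is not at stake.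
- **Fallback (sets out from 12, returns at 14):** Saponification with KOH in aqueous MeOH, which also opens the lactone, gives dipotassium 2-(4-benzyloxy-3,5-dimethoxybenzyl)-2-[(2R)-1-(4-benzyloxy-3,5-dimethoxyphenyl)-3-hydroxypropan-2-yl]malonate F3. Acidification with aqueous HCl relactonises it to (3R,4R)-3,4-bis(4-benzyloxy-3,5-dimethoxybenzyl)-2-oxotetrahydrofuran-3-carboxylic acid F4. Thermal decarboxylation in toluene at 110 °C, followed by the same catalytic KOt-Bu equilibration, leads to 14. If the equilibrium position itself proves unsatisfactory, the kinetic alkylation described under step 7 is the remedy.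

**Step 1.**
- **What may go wrong:** Enantiomeric purity may be partly lost, because a minor share of the malonate can displace chloride directly instead of opening the epoxide, and that pathway leads to the mirror-image lactone. Oligomerisation of 1 under alkoxide may also lower the yield.
- **Fallback (sets out from 2, returns at 3):** (R)-Glycidol is converted with Tf2O and pyridine (CH2Cl2, −20 °C) into (S)-glycidyl trifluoromethanesulfonate F5. The sodium salt of 2 (NaH, THF, 0 °C, then catalytic NaOMe) displaces the triflate exclusively and then closes the cyclopropane and the lactone. Because the three-carbon unit is now attached through the former leaving-group carbon and not through the epoxide CH2, the glycidyl unit of spatial sense opposite to 1 is required; this is the (S)-triflate derived from (R)-glycidol.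

**Step 3.**
- **What may go wrong:** Initiation may be slow with the electron-rich bromide, and Wurtz-type homocoupling to the biaryl may occur during the prolonged heating then needed, giving a reagent solution of low and uncertain titre.
- **Fallback (sets out from 5, returns at 6):** Bromine–lithium exchange (n-BuLi, THF, −78 °C) gives (4-benzyloxy-3,5-dimethoxyphenyl)lithium F6, which is transmetalated with MgBr2·OEt2 to give 6 at low temperature.

## Further compounds

F1 | step 7 | methyl (4R)-4-(4-benzyloxy-3,5-dimethoxybenzyl)-2-oxotetrahydrofuran-3-carboxylate (C3 epimers) | COC(=O)C1C(=O)OC[C@@H]1Cc1cc(OC)c(OCc2ccccc2)c(OC)c1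
F2 | step 7 | (4R)-4-(4-benzyloxy-3,5-dimethoxybenzyl)dihydrofuran-2(3H)-one | O=C1C[C@@H](Cc2cc(OC)c(OCc3ccccc3)c(OC)c2)CO1
F3 | step 8 | dipotassium 2-(4-benzyloxy-3,5-dimethoxybenzyl)-2-[(2R)-1-(4-benzyloxy-3,5-dimethoxyphenyl)-3-hydroxypropan-2-yl]malonate | [K+].[K+].COc1cc(C[C@@H](CO)C(Cc2cc(OC)c(OCc3ccccc3)c(OC)c2)(C(=O)[O-])C(=O)[O-])cc(OC)c1OCc1ccccc1
F4 | step 8 | (3R,4R)-3,4-bis(4-benzyloxy-3,5-dimethoxybenzyl)-2-oxotetrahydrofuran-3-carboxylic acid | COc1cc(C[C@H]2COC(=O)[C@]2(C(=O)O)Cc3cc(OC)c(OCc4ccccc4)c(OC)c3)cc(OC)c1OCc1ccccc1
F5 | step 1 | (S)-glycidyl trifluoromethanesulfonate | O=S(=O)(OC[C@@H]1CO1)C(F)(F)F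
F6 | step 3 | (4-benzyloxy-3,5-dimethoxyphenyl)lithium | COc1cc([Li])cc(OC)c1OCc1ccccc1
A1 | alternative 1 | (2R,3R)-1,4-bis(4-benzyloxy-3,5-dimethoxyphenyl)-2,3-bis[(tert-butyldimethylsilyloxy)methyl]butane | COc1cc(C[C@@H](CO[Si](C)(C)C(C)(C)C)[C@H](CO[Si](C)(C)C(C)(C)C)Cc2cc(OC)c(OCc3ccccc3)c(OC)c2)cc(OC)c1OCc1ccccc1
A2 | alternative 1 | bis(1,3-dioxoisoindolin-2-yl) (3R,4R)-3,4-bis[(tert-butyldimethylsilyloxy)methyl]hexanedioate | O=C(C[C@@H](CO[Si](C)(C)C(C)(C)C)[C@H](CO[Si](C)(C)C(C)(C)C)CC(=O)ON1C(=O)c2ccccc2C1=O)ON1C(=O)c2ccccc2C1=O
A3 | alternative 2 | 2-[(2R,3R)-1,4-bis(4-benzyloxy-3,5-dimethoxyphenyl)-3-(benzyloxymethyl)butan-2-yl]-4,4,5,5-tetramethyl-1,3,2-dioxaborolane | COc1cc(C[C@@H](B2OC(C)(C)C(C)(C)O2)[C@H](COCc2ccccc2)Cc2cc(OC)c(OCc3ccccc3)c(OC)c2)cc(OC)c1OCc1ccccc1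
A4 | alternative 2 | 2-[(2S)-1-(benzyloxy)-3-(4-benzyloxy-3,5-dimethoxyphenyl)propan-2-yl]-4,4,5,5-tetramethyl-1,3,2-dioxaborolane | CC1(C)OB(OC1(C)C)[C@H](COCc1ccccc1)Cc1cc(OC)c(OCc2ccccc2)c(OC)c1
A5 | alternative 2 | vinylmagnesium bromide | C=C[Mg]Br
A6 | alternative 3 | (3R,4R,5R)-3-(4-benzyloxy-3,5-dimethoxybenzyl)-4-[2-(4-benzyloxy-3,5-dimethoxyphenyl)-1,3-dithian-2-yl]-5-[(1R,2S,5R)-menthyloxy]dihydrofuran-2(3H)-one | COc1cc(C2(SCCCS2)[C@@H]3[C@H](C(=O)O[C@H]3O[C@@H]4C[C@H](C)CC[C@H]4C(C)C)Cc5cc(OC)c(OCc6ccccc6)c(OC)c5)cc(OC)c1OCc1ccccc1
A7 | alternative 3 | (5R)-5-[(1R,2S,5R)-menthyloxy]furan-2(5H)-one | O=C1O[C@@H](O[C@@H]2C[C@H](C)CC[C@H]2C(C)C)C=C1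
A8 | alternative 3 | 2-(4-benzyloxy-3,5-dimethoxyphenyl)-1,3-dithiane | COc1cc(C2SCCCS2)cc(OC)c1OCc1ccccc1
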